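3 questions stand on this flask, and 2 times answer them.

the same everywhere: gas phase 11 mM (held)
- Sunday's: substrate 13 mM; catalyst 14 µM; run made earlier
- Saturday's: substrate 30 mM; catalyst 14 µM; run made earlier
- Wednesday's: substrate 20 mM; catalyst 7 µM; run made earlier
- flask: substrate 20 mM; catalyst 14 µM; time 6.0 d

- Sunday's (time / d: target / %, substrate / %): 0.500: 4.2, 95.7; 1.67: 23.3, 74.9; 3.00: 39.7, 56.0; 4.00: 50.8, 44.8; 6.00: 61.3, 28.8
- Saturday's (time / d: target / %, substrate / %): 0.500: 3.7, 96.7; 1.67: 20.8, 80.2; 3.00: 37.6, 60.5; 4.00: 45.9, 49.6; 6.00: 58.7, 31.7
- Wednesday's (time / d: target / %, substrate / %): 1.25: 9.0, 92.9; 2.50: 20.9, 79.4; 4.00: 32.2, 67.3; 5.00: 36.6, 60.5; 6.00: 44.3, 52.7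

(standard deviation of a reading: 1 percentage point)

- at the start none of the gas is dissolved
- what was read earlier has a scatter of 1 percentage point, one standard deviation
- candidate steps: substrate + dissolved gas + catalyst -> catalyst + target; gas phase <-> dissolved gas; target + catalyst <-> isomer of the product + catalyst

- violet: doubling the amount of catalyst, all else as stated
- grey: doubling the transfer coefficient of the gas phase, all else as stated
- amber: doubling the saturation concentration of gas phase, all else as stated

- amount of target at 6.0 d, in percent of the substrate charged
- the change that raises the amount of target at 6.0 d, in percent of the substrate charged most ("none" if none brings more than 2 percentage points) (violet / grey / amber / none)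
- amount of target at 6.0 d, in percent of the substrate charged, after grey

Follow one molecule. As substrate it waits a mean time tA before becoming target. You read this from the substrate left at the last readings of Sunday's and Saturday's runs, whose charges bracket the flask's:

tA = 5.01 d

As target it waits tE before becoming isomer of the product. Divide the target-time spent by the isomer formed, taking the missing balance at the end as isomer and the middle reading of target as its mean:

tE = 23.8 d

S = tE/tA = 4.74

This ratio of waits is the selectivity factor. The wait as target is longer than the wait as substrate, and my reckoning for the flask is

c target / c substrate charged = S/(S − 1) · (exp(−t/tE) − exp(−t/tA)) = 60.2 %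

Wednesday's run, with half the catalyst, lost substrate at 0.107 /d against 0.200 /d. Taking both steps as proportional to catalyst, violet divides both times by 2 and keeps S, and my reckoning gives 64.9 %. If dissolved gas follows its saturation, amber divides tA by 2 and keeps tE, and my reckoning gives 76.7 %, which is more than for violet.

The forecast gave 60 %, amber as best, and 62 % after grey, since amber “speeds only the main step”.

    substrate + dissolved gas + catalyst → catalyst + target (k = 1120 /M²/min)
    gas phase ⇌ dissolved gas, rate k2*(csat - [dissolved gas]) (kL = 0.00132 /min)
    target + catalyst ⇌ isomer of the product + catalyst, rate k3*[catalyst]*[target] forward; the back reaction follows from the equilibrium constant (K = 0.574, k = 2.26 /M/min)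

The flask gives 61.7 % against my 60.2 %, 64.7 % after grey, and amber as best, with a gain of 18 percentage points. Now take the neighbouring flask with 0.0035 mM of catalyst, the other charges and the time held. In my reckoning, a quarter of the catalyst stretches tA to 20.1 d and tE to 95.1 d, while S stays 4.74. The reckoning then gives 25.0 % of target. That neighbouring flask gives 26.9 % of target, with 72 % of the substrate left.

The runs stem from a simulated flask with made-up constants.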